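Late in the earlier runs, from 8.00 min to 15.0 min, product falls and substrate climbs back, and that is the stretch to watch when you repeat the run. Summed over the three runs, substrate regains 7.6 percentage points while product loses 10 points, so substrate gets back less. Some material is standing elsewhere: at the first reading of Saturday's run, substrate and product make up 73.3% of the charge.

| flask | substrate | reagent in the second phase | remark | time | volume of the second phase over the first |
|---|---|---|---|---|---|
| Saturday's | 0.14 M | 0.15 M | run made earlier |  |  |
| Thursday's | 0.22 M | 0.15 M | run made earlier |  |  |
| Sunday's | 0.10 M | 0.075 M | run made earlier |  |  |
| flask | 0.10 M | 0.150 M |  | 12 min | 0.25 |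

- Saturday's (time / min: product / %, substrate / %): 1.33: 8.7, 64.6; 2.50: 13.5, 60.9; 5.00: 22.4, 55.6; 8.00: 21.7, 58.5; 15.0: 17.7, 59.9
- Thursday's (time / min: product / %, substrate / %): 1.33: 7.8, 64.8; 2.50: 14.3, 60.9; 5.00: 20.0, 57.4; 8.00: 19.9, 58.2; 15.0: 15.3, 60.7
- Sunday's (time / min: product / %, substrate / %): 1.33: 4.6, 67.0; 2.50: 9.8, 64.5; 5.00: 12.1, 61.8; 8.00: 12.7, 60.0; 15.0: 10.8, 63.7

(standard deviation of a reading: 1 percentage point)

- the best time, 12 min at the latest, for product
- the amount of product, in percent of the substrate charged, at that time
- earliest time at which at least nineteen twentieths of that best amount are there, in min
- latest time at which they still are, in min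

You can get the share that stands as substrate in two ways. The first takes the level at the first reading, summed over the three runs:

f = substrate / (charge − product) = 0.704

The second takes the late slope:

f = substrate regained / product lost = 0.724

This is the free share, the part of the charge not turned into product that stands as substrate. The two ways use different readings, a level early and a slope late, and they agree. The slope is the rougher of the two, since it rests on small differences between readings that each scatter by 1 point. So I carry the first value, as a fast pre-equilibrium between substrate and the missing part:

c(substrate) = f × (charge − c(product)), in percent of the charge

By this rule, substrate reaches its lowest point when product reaches its highest.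

The forecast reads the missing part as “a fast reversible side pool holding about 30% of the material”. For this flask, charged with the 0.150 M of reagent in the second phase that Saturday's run was also charged with, it gives 22% of product at 6.4 min, with the window from 4.5 min to 8.8 min. My own reckoning adds that substrate in this flask should then stand at 54.9%.

The flask gives 22.1% of product at 5.84 min, with the window from 3.92 min to 9.02 min, so the forecast held within its margins.

    reagent in the reaction phase → decomposed reagent (k = 0.00196 /s)
    reagent in the reaction phase ⇌ reagent in the second phase, rate k2*([reagent in the reaction phase] - [reagent in the second phase]/K2) per volume of the first phase (partition coefficient = 5.71, kL = 0.00776 /s)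
    substrate + reagent in the reaction phase ⇌ product (K = 10.4 /M, k = 0.148 /M/s)
    substrate ⇌ dormant form (K = 0.410, k = 0.0402 /s)

The missing part is the dormant form. At 5.84 min this flask holds 22.1% of product, so the rule gives 54.8% of substrate, and 55.2% stood there. The neighbouring flask has 0.40 M of substrate with all else held, and its best is 15.5% of product. At 12.0 min it holds 14.8% of product, so the same rule gives 60.0% of substrate, and the neighbouring flask has 60% of its charge still there as substrate.

The runs stem from a simulated flask with made-up constants, and the scatter is random.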